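Taking the racemization catalyst from 4 mol% in the amber run to 6 mol% in the violet run took the total product at 10.0 min from 81.0% to 80.0%, a step of 1 percentage point against a scatter of 1.5 points per reading, so between those two loadings the readings show no change in the yield.

| flask | left-handed substrate | right-handed substrate | partner | racemization catalyst | precatalyst | remark | time |
|---|---|---|---|---|---|---|---|
| amber | 0.050 M | 0.050 M | 4 equiv | 4 mol% | 0.1 mol% | run made earlier |  |
| violet | 0.050 M | 0.050 M | 4 equiv | 6 mol% | 0.1 mol% | run made earlier |  |
| flask | 0.050 M | 0.050 M | 4.00 equiv | 8 mol% | 0.1 mol% |  | 10 min |
- amber (time / min: left-handed product / %, right-handed product / %): 1.50: 19, 10; 3.00: 31, 17; 5.00: 40, 22; 6.00: 44, 23; 8.00: 52, 26; 10.0: 55, 26; 12.0: 57, 25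
- violet (time / min: left-handed product / %, right-handed product / %): 0.667: 11, 5; 2.00: 23, 14; 3.00: 30, 17; 5.00: 42, 19; 8.00: 53, 26; 10.0: 54, 26; 12.0: 59, 29

(each reading ± 1.5 percentage points)
- free catalyst is single-handed; left-handed substrate and right-handed substrate are mirror images of each other, charged as a racemate, each of them at the stated concentration
- the earlier runs were read with a standard deviation of 1.5 percentage points
- steps under discussion: partner + free catalyst + right-handed substrate -> free catalyst + right-handed product; partner -> decomposition product; partner + free catalyst + left-handed substrate -> free catalyst + left-handed product; left-handed substrate + racemization catalyst <-> right-handed substrate + racemization catalyst; partner + precatalyst -> free catalyst + spent reagent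
- an excess is below zero if the other one leads
* left-handed product and right-handed product together, in percent of the left-handed substrate and right-handed substrate charged together, at 10 min
* excess of left-handed product over right-handed product in the product at 10 min
* whether the exchange between left-handed substrate and right-handed substrate keeps pace with the reaction: how far the product's excess at 10 min gets from its value without exchange to its value with instant exchange (above 80% keeps pace, below 20% hardly takes part, else lags behind)

The excess at that time reads 35.8% and 35.0%, and I take it over as read. Left-handed product reads 55% in the amber run although left-handed substrate was half of the charge, so right-handed substrate has crossed over, and you may treat the two substrates as one pool of concentration c_pool, which falls at κ·c_partner·c_pool with one partner spent per substrate. Integrated: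

ln[(c_partner/c_partner,start)/(c_pool/c_pool,start)] = (c_partner,start − c_pool,start)·κ·t

The mean yield of the two runs, 80.5%, gives the pool constant κ, a pseudo-rate constant at this precatalyst loading, 1.12 M⁻¹ min⁻¹. This is the number that must be known well, since with half of it the integrated law puts the yield of the new flask at 60.0%. With κ itself I expect 80.5% for the new flask.

The forecast, higher than my figure, says 82% at an excess of 34%, and that the exchange keeps pace, holding that “exchange is already nearly complete”.

The new flask gives 82.5% at an excess of 35.4%, and the exchange keeps pace, at 87% of the way.

    partner + free catalyst + right-handed substrate → free catalyst + right-handed product (k = 258 M⁻² s⁻¹)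
    partner → decomposition product (k = 2.59 × 10⁻⁵ s⁻¹)
    partner + free catalyst + left-handed substrate → free catalyst + left-handed product (k = 578 M⁻² s⁻¹)
    left-handed substrate + racemization catalyst ⇌ right-handed substrate + racemization catalyst, rate k4*[racemization catalyst]*[left-handed substrate] forward; the back reaction follows from the equilibrium constant (k = 4.16 M⁻¹ s⁻¹)
    partner + precatalyst → free catalyst + spent reagent (k = 0.752 M⁻¹ s⁻¹)

In the new flask at 10.0 min the exchange relaxes with a half-life of 0.347 min while the making of left-handed product alone gives left-handed substrate one of 3.5 min, ten times as long, and the two substrates stand at 8.49% and 8.98%. Read from this flask's yield the pool constant is 1.21 M⁻¹ min⁻¹. Carrying 1.12 M⁻¹ min⁻¹ to a second flask, the same charge but with 1.00 equiv of partner, where partner is the limiting reagent, gives 30.0%, and that flask stands at 30.8%.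

The data stem from a simulated flask on assumed constants, noise included.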